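The anisyl–CH2 bond is disconnected together with the imidazole N1–C5 bond. A palladium-catalysed aminoarylation cascade joins 4-iodoanisole to a tyrosine-derived N-propargylformamidine: 5-exo-dig attack of the amidine nitrogen on the aryl-palladium-activated alkyne, C–C reductive elimination and a 1,3-hydrogen shift create the aryl–CH2 bond, close the imidazole ring and aromatise it in one operation. The step exploits the CH2 group between the anisole ring and imidazole C5: a 5-(arylmethyl)imidazole is the aromatic tautomer of a 5-arylidene-imidazoline, so this CH2 can be the terminal carbon of an alkyne. The precursor is the formamidine of 1-[4-(benzyloxy)phenyl]but-3-yn-2-amine; debenzylation and O-sulfation follow.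

Key step: step 4

Remark: the target is taken as the free acid drawn (expected to exist as the imidazolium aryl sulfate zwitterion, the two imidazole tautomers being equivalent); the stereocentre of intermediates 1–8 is drawn (S) because L-tyrosine is the source, but it is erased in step 4, so its integrity is immaterial; compound 1 is assumed to be a catalogue amino acid derivative.

Step 1
Reactants: 1 N-Boc-O-benzyl-L-tyrosine methyl ester
Product: 3 tert-butyl N-[(2S)-1-[4-(benzyloxy)phenyl]but-3-yn-2-yl]carbamate, via N-Boc-O-benzyl-L-tyrosinal 2 (not isolated)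
Conditions: DIBAL-H, CH2Cl2, −78 °C; MeOH quench; then K2CO3, Ohira–Bestmann reagent, MeOH, 0 °C → rt
Reagents that add atoms: Ohira–Bestmann reagent, dimethyl (1-diazo-2-oxopropyl)phosphonate, COP(=O)(OC)C(=[N+]=[N-])C(C)=O
Why: Partial reduction of the ester with DIBAL-H at −78 °C should stop at the aluminium hemiacetal, which releases aldehyde 2 on methanol quench, and Seyferth–Gilbert homologation with the Ohira–Bestmann reagent then converts CHO into C≡CH in the same flask; the α-stereocentre is carried over from L-tyrosine and any epimerisation would be of no consequence.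

Step 2
Reactants: 3 tert-butyl N-[(2S)-1-[4-(benzyloxy)phenyl]but-3-yn-2-yl]carbamate
Product: 4 (2S)-1-[4-(benzyloxy)phenyl]but-3-yn-2-amine
Conditions: HCl (4 M in 1,4-dioxane), rt; then aq NaHCO3, CH2Cl2 extraction
Reagents that add atoms: none
Why: Acidolysis of the Boc carbamate (loss of the tert-butyl cation, then decarboxylation) should proceed cleanly at room temperature, where the benzyl aryl ether and the terminal alkyne are stable.

Step 3
Reactants: 4 (2S)-1-[4-(benzyloxy)phenyl]but-3-yn-2-amine; 5 ethyl formimidate hydrochloride
Product: 6 N-[(2S)-1-[4-(benzyloxy)phenyl]but-3-yn-2-yl]formamidine hydrochloride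
Conditions: 5 (1.3 equiv), abs. EtOH, 0 °C → rt; evaporate, triturate with Et2O
Reagents that add atoms: none
Why: Pinner-type amidine synthesis, in which the primary amine adds to the imidate salt and ethanol is expelled to give the N-monosubstituted formamidinium chloride, with excess imidate and low temperature disfavouring exchange with a second amine.

Step 4
Reactants: 6 N-[(2S)-1-[4-(benzyloxy)phenyl]but-3-yn-2-yl]formamidine hydrochloride; 7 4-iodoanisole
Product: 9 4-[4-(benzyloxy)benzyl]-5-(4-methoxybenzyl)-1H-imidazole, via arylidene-imidazoline 8 (not isolated)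
Conditions: 7 (1.3 equiv), Pd(PPh3)4 (5 mol %), Cs2CO3 (3 equiv), DMF, 80 °C, argon
Reagents that add atoms: none
Why: Oxidative addition of 7 to Pd(0) gives an arylpalladium(II) iodide that π-activates the terminal alkyne of the free-based amidine, the terminal formamidine nitrogen attacks the internal alkyne carbon anti to palladium, and C–C reductive elimination from the resulting vinyl(aryl)palladium places the anisyl group on the former terminal carbon to give 8. A base-mediated 1,3-prototropic shift of the C4–H to the exocyclic carbon then aromatises 8 to imidazole 9, turning the arylidene carbon into the anisyl–CH2 group. The closest known reaction type is the palladium-catalysed coupling–cyclisation (alkyne aminoarylation) of N-propargyl amides, amidines and guanidines with aryl halides or triflates, which gives 5-benzyloxazoles and 4-benzylimidazoles. The imidazole ring is closed in the 5-exo-dig mode by N1–C5 bond formation. No stereocentre is created: the only one present (C4 of 8) is erased by the aromatisation, and the alkene geometry of 8 is without consequence. The step needs arylative rather than simple base-induced cyclisation and 5-exo rather than 6-endo attack, which the fast oxidative addition of the aryl iodide (used in excess), the short N–C–N tether and the terminal alkyne should secure; a competing copper-free Sonogashira coupling followed by 5-exo-dig hydroamination would converge on the same product.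

Step 5
Reactants: 9 4-[4-(benzyloxy)benzyl]-5-(4-methoxybenzyl)-1H-imidazole
Product: 10 4-{[5-(4-methoxybenzyl)-1H-imidazol-4-yl]methyl}phenol
Conditions: H2 (1 atm), 10 % Pd/C, MeOH–AcOH, rt; filter, neutralise
Reagents that add atoms: none
Why: Hydrogenolysis of the benzyl aryl ether over Pd/C, with acetic acid protonating the imidazole to limit catalyst poisoning, should leave the methyl ether and the two aryl–CH2–imidazole units untouched.

Step 6
Reactants: 10 4-{[5-(4-methoxybenzyl)-1H-imidazol-4-yl]methyl}phenol
Product: 11 Melanocin F, 4-{[5-(4-methoxybenzyl)-1H-imidazol-4-yl]methyl}phenyl hydrogen sulfate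
Conditions: SO3·pyridine (3 equiv), pyridine, rt; then H2O; reversed-phase C18, H2O/MeCN (neutral)
Reagents that add atoms: sulfur trioxide–pyridine complex, O=S(=O)([O-])[n+]1ccccc1
Why: O-Sulfation of a phenol with the sulfur trioxide–pyridine complex is standard, and any N-sulfonated imidazole formed alongside is a labile sulfonyl-azole that should hydrolyse in the aqueous work-up, so the aryl sulfate is expected as the zwitterion under neutral isolation.

Compound list
1 | N-Boc-O-benzyl-L-tyrosine methyl ester | COC(=O)[C@H](Cc1ccc(OCc2ccccc2)cc1)NC(=O)OC(C)(C)C | starting material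
2 | N-Boc-O-benzyl-L-tyrosinal, tert-butyl N-[(2S)-1-[4-(benzyloxy)phenyl]-3-oxopropan-2-yl]carbamate | O=C[C@H](Cc1ccc(OCc2ccccc2)cc1)NC(=O)OC(C)(C)C | intermediate (not isolated)
3 | tert-butyl N-[(2S)-1-[4-(benzyloxy)phenyl]but-3-yn-2-yl]carbamate | C#C[C@H](Cc1ccc(OCc2ccccc2)cc1)NC(=O)OC(C)(C)C | intermediate
4 | (2S)-1-[4-(benzyloxy)phenyl]but-3-yn-2-amine | C#C[C@H](Cc1ccc(OCc2ccccc2)cc1)N | intermediate
5 | ethyl formimidate hydrochloride | CCOC=N.Cl | starting material
6 | N-[(2S)-1-[4-(benzyloxy)phenyl]but-3-yn-2-yl]formamidine hydrochloride | Cl.C#C[C@H](Cc1ccc(OCc2ccccc2)cc1)NC=N | intermediate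
7 | 4-iodoanisole | COc1ccc(I)cc1 | starting material
8 | (4S,5E)-4-[4-(benzyloxy)benzyl]-5-(4-methoxybenzylidene)-4,5-dihydro-1H-imidazole | COc1ccc(/C=C2/NC=N[C@H]2Cc2ccc(OCc3ccccc3)cc2)cc1 | intermediate (not isolated)
9 | 4-[4-(benzyloxy)benzyl]-5-(4-methoxybenzyl)-1H-imidazole | COc1ccc(Cc2[nH]cnc2Cc2ccc(OCc3ccccc3)cc2)cc1 | intermediate
10 | 4-{[5-(4-methoxybenzyl)-1H-imidazol-4-yl]methyl}phenol | COc1ccc(Cc2[nH]cnc2Cc2ccc(O)cc2)cc1 | intermediate
11 | Melanocin F | COc1ccc(Cc2[nH]cnc2Cc2ccc(OS(=O)(=O)O)cc2)cc1 | target

Total step count: 6. Longest linear sequence: 6 steps (1 → 3 → 4 → 6 → 9 → 10 → 11).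

Steps most likely to fail

Step 4. The base-induced, non-arylative cycloisomerisation of the free amidine (giving a 5-methylimidazole), or its loss by hydrolysis or N-arylation, may outrun the palladium cascade. The fallback separates C–C bond formation from ring closure and sets out from 3. Sonogashira coupling of 3 with 7 (PdCl2(PPh3)2, CuI, Et3N, THF, rt) should give tert-butyl N-[(2S)-1-[4-(benzyloxy)phenyl]-4-(4-methoxyphenyl)but-3-yn-2-yl]carbamate F1. Boc removal (HCl/dioxane, then NaHCO3) should give (2S)-1-[4-(benzyloxy)phenyl]-4-(4-methoxyphenyl)but-3-yn-2-amine F2. Treatment with 5 in EtOH should give N-[(2S)-1-[4-(benzyloxy)phenyl]-4-(4-methoxyphenyl)but-3-yn-2-yl]formamidine hydrochloride F3. Base-mediated 5-exo-dig hydroamination and prototropic aromatisation (Cs2CO3, DMF, 80 °C) is expected to come back to the route at 9.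

Step 3. The first-formed formamidine may exchange with a second molecule of amine to give the N,N'-disubstituted formamidine, or the hygroscopic imidate and amidine salts may hydrolyse to the formamide. The fallback builds the amidine in two stages and sets out from 4. Condensation with N,N-dimethylformamide dimethyl acetal (toluene, 60 °C) should give the stable N'-[(2S)-1-[4-(benzyloxy)phenyl]but-3-yn-2-yl]-N,N-dimethylformamidine F4. Amidine exchange with NH4Cl (EtOH, 60 °C, loss of volatile dimethylamine) should come back to the route at 6.

Step 6. Sulfation may be incomplete or unselective (persistent N-sulfonation of the imidazole), and the sulfate may be lost during purification of the zwitterion. The fallback uses a protected sulfate and sets out from 10. Reaction with 2,2,2-trichloroethyl chlorosulfate (Et3N, DMAP, THF; MeOH work-up to cleave any N-sulfuryl imidazole) should give the chromatographable diester 4-{[5-(4-methoxybenzyl)-1H-imidazol-4-yl]methyl}phenyl 2,2,2-trichloroethyl sulfate F5. Reductive removal of the trichloroethyl group (Zn, HCO2NH4, MeOH, rt) should come back to the route at 11.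

Further compounds
F1 | step 4 | tert-butyl N-[(2S)-1-[4-(benzyloxy)phenyl]-4-(4-methoxyphenyl)but-3-yn-2-yl]carbamate | COc1ccc(C#C[C@H](Cc2ccc(OCc3ccccc3)cc2)NC(=O)OC(C)(C)C)cc1
F2 | step 4 | (2S)-1-[4-(benzyloxy)phenyl]-4-(4-methoxyphenyl)but-3-yn-2-amine | COc1ccc(C#C[C@H](Cc2ccc(OCc3ccccc3)cc2)N)cc1
F3 | step 4 | N-[(2S)-1-[4-(benzyloxy)phenyl]-4-(4-methoxyphenyl)but-3-yn-2-yl]formamidine hydrochloride | Cl.COc1ccc(C#C[C@H](Cc2ccc(OCc3ccccc3)cc2)NC=N)cc1
F4 | step 3 | N'-[(2S)-1-[4-(benzyloxy)phenyl]but-3-yn-2-yl]-N,N-dimethylformamidine | C#C[C@H](Cc1ccc(OCc2ccccc2)cc1)N=CN(C)C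
F5 | step 6 | 4-{[5-(4-methoxybenzyl)-1H-imidazol-4-yl]methyl}phenyl 2,2,2-trichloroethyl sulfate | COc1ccc(Cc2[nH]cnc2Cc2ccc(OS(=O)(=O)OCC(Cl)(Cl)Cl)cc2)cc1
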